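**Retrosynthetic overview**

- Labels: rings A (resorcinol) and D (monophenol) are the arenes of the 9,10-dihydrophenanthrene, ring B is the fused catechol and ring C the pendant catechol. C7 is the dihydrophenanthrene CH2, C8 its CH (bonded to rings B and D), C9 the CH bearing ring C, and C10 the CH2 between C9 and ring D.
- Feature and key disconnection (C9–C10): C10 sits on ring D, where it can be carried as a formyl group, and C9 is benzylic and para to the ring C oxygen, so it can be unveiled as the exocyclic carbon of a ring C para-quinone methide. A carbene-bound acyl anion at C10 adds to C9 and closes the seven-membered ring last; C10=O is then removed and the ethers cleaved.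
- Quinone methide precursor: a C9 sulfone made from the carbinol obtained by adding the ring B aryllithium to protected vanillin (C9–ring B bond).
- C8–ring B bond and the C8 stereocentre: enantioselective benzylic C–H arylation of the dihydrophenanthrene aldehyde, directed by the same ring D formyl group through a transient tert-leucine imine.
- Ring order: rings A and D are joined first (central six-membered ring by intramolecular direct arylation of a bibenzyl from 3,5-dibromoanisole), then ring B is attached, ring C added, and the seven-membered ring closed in the key step.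

Key step: step 11

Assumption (remark on the chemistry): the sense of induction of the two chiral catalysts is not predicted here. tert-Leucine (step 6) and the (5aS,10bR) triazolium salt (step 11) stand for whichever commercial enantiomer of each gives the configurations drawn, and the ketone with H8 and H9 cis is taken to be the more stable C9 epimer.

**Route**

Step 1
Reactants: 1 3,5-dibromoanisole
Product: 3 2,6-dibromo-4-methoxybenzaldehyde, via aryllithium 2 (not isolated)
Conditions: LiN(iPr)2 (1.1 equiv), THF, −78 °C; DMF, −78 to 0 °C; 1 M HCl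
Reagents that add atoms: N,N-dimethylformamide, CN(C)C=O
Why: Directed deprotonation by the lithium amide removes the most acidic ring hydrogen, the one flanked by both bromines, and DMF formylates the aryllithium (lithiation–formylation), the low temperature preventing loss of LiBr to an aryne.

Step 2
Reactants: 3 2,6-dibromo-4-methoxybenzaldehyde; 4 diethyl (3,5-dimethoxybenzyl)phosphonate
Product: 5 (E)-1,3-dibromo-2-[2-(3,5-dimethoxyphenyl)ethenyl]-5-methoxybenzene
Conditions: NaH, THF, 0 °C to rt
Reagents that add atoms: none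
Why: Horner–Wadsworth–Emmons olefination of the hindered, non-enolisable aldehyde with the benzylic phosphonate anion should give the stilbene, mainly E, whose geometry is irrelevant because the double bond is reduced next.

Step 3
Reactants: 5 (E)-1,3-dibromo-2-[2-(3,5-dimethoxyphenyl)ethenyl]-5-methoxybenzene
Product: 6 1,3-dibromo-2-[2-(3,5-dimethoxyphenyl)ethyl]-5-methoxybenzene
Conditions: H2 (1 atm), 5% Pt/C (sulfided), EtOAc, rt
Reagents that add atoms: none
Why: Heterogeneous catalytic hydrogenation over sulfided platinum saturates the stilbene double bond while leaving the two aryl bromides untouched.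

Step 4
Reactants: 6 1,3-dibromo-2-[2-(3,5-dimethoxyphenyl)ethyl]-5-methoxybenzene
Product: 8 3-bromo-2-[2-(3,5-dimethoxyphenyl)ethyl]-5-methoxybenzaldehyde, via aryllithium 7 (not isolated)
Conditions: n-BuLi (1.0 equiv), THF, −78 °C; DMF; 1 M HCl
Reagents that add atoms: N,N-dimethylformamide, CN(C)C=O
Why: Bromine–lithium exchange with one equivalent of n-BuLi touches only one of the two equivalent bromines, a second exchange on an aryllithium being much slower, and DMF formylates the aryllithium.

Step 5
Reactants: 8 3-bromo-2-[2-(3,5-dimethoxyphenyl)ethyl]-5-methoxybenzaldehyde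
Product: 9 3,5,7-trimethoxy-9,10-dihydrophenanthrene-1-carbaldehyde
Conditions: Pd(OAc)2 (5 mol %), PCy3·HBF4 (10 mol %), pivalic acid (30 mol %), K2CO3 (2 equiv), N,N-dimethylacetamide, 130 °C
Reagents that add atoms: none
Why: Intramolecular palladium-catalysed direct arylation (oxidative addition of zerovalent palladium to the ring D C–Br bond, then concerted metalation–deprotonation of ring A) closes the central six-membered ring, and because the two ortho C–H bonds of the 3,5-dimethoxyphenyl ring are equivalent a single dihydrophenanthrene should result.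

Step 6
Reactants: 9 3,5,7-trimethoxy-9,10-dihydrophenanthrene-1-carbaldehyde; 10 1-bromo-2-iodo-4,5-dimethoxybenzene
Product: 12 (10S)-10-(2-bromo-4,5-dimethoxyphenyl)-3,5,7-trimethoxy-9,10-dihydrophenanthrene-1-carbaldehyde, via tert-leucine aldimine 11 (not isolated)
Conditions: Pd(OAc)2 (10 mol %), tert-leucine (20 mol %, the enantiomer that delivers 12), AgOCOCF3 (1.5 equiv), 1,1,1,3,3,3-hexafluoropropan-2-ol/AcOH (9:1), 90 °C
Reagents that add atoms: none
Why: Palladium-catalysed enantioselective benzylic C(sp3)–H arylation of a 2-alkylbenzaldehyde through a chiral transient directing group: the formyl group condenses reversibly with tert-leucine, the imine–carboxylate chelate brings divalent palladium to one of the two enantiotopic C8–H bonds (six-membered palladacycle, out of reach of C7), and oxidative addition of the aryl iodide to give tetravalent palladium followed by reductive elimination forms the C8–ring B bond with the C8 configuration set by the amino acid, the C–Br bond of 10 being inert in this cycle.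

Step 7
Reactants: 12 (10S)-10-(2-bromo-4,5-dimethoxyphenyl)-3,5,7-trimethoxy-9,10-dihydrophenanthrene-1-carbaldehyde
Product: 13 (10S)-10-(2-bromo-4,5-dimethoxyphenyl)-1-(dimethoxymethyl)-3,5,7-trimethoxy-9,10-dihydrophenanthrene
Conditions: HC(OMe)3, TsOH·H2O (cat.), MeOH, rt
Reagents that add atoms: trimethyl orthoformate, COC(OC)OC; methanol, CO
Why: Acid-catalysed acetalisation, with the orthoformate as water scavenger, masks the formyl group as its dimethyl acetal so that it survives the organolithium of step 9.

Step 8
Reactants: 14 vanillin (4-hydroxy-3-methoxybenzaldehyde)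
Product: 15 3-methoxy-4-(oxan-2-yloxy)benzaldehyde (racemic tetrahydropyranyl ether)
Conditions: 3,4-dihydro-2H-pyran, pyridinium p-toluenesulfonate (cat.), CH2Cl2, rt
Reagents that add atoms: 3,4-dihydro-2H-pyran, C1=COCCC1
Why: Acid-catalysed addition of the phenol to the enol ether (tetrahydropyranyl protection) gives an acetal that is inert to organolithiums and falls off under the mild acid of step 10; its new acetal centre is racemic and is removed later.

Step 9
Reactants: 13 (10S)-10-(2-bromo-4,5-dimethoxyphenyl)-1-(dimethoxymethyl)-3,5,7-trimethoxy-9,10-dihydrophenanthrene; 15 3-methoxy-4-(oxan-2-yloxy)benzaldehyde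
Product: 17 {2-[(10R)-1-(dimethoxymethyl)-3,5,7-trimethoxy-9,10-dihydrophenanthren-10-yl]-4,5-dimethoxyphenyl}[3-methoxy-4-(oxan-2-yloxy)phenyl]methanol (mixture of epimers at the carbinol and oxane acetal carbons), via ring B aryllithium 16 (not isolated)
Conditions: n-BuLi (1.05 equiv), THF, −78 °C; then 15, −78 to −20 °C; aq. NH4Cl
Reagents that add atoms: none
Why: Bromine–lithium exchange on ring B followed by 1,2-addition of the aryllithium to the aldehyde forms the C9–ring B bond; the carbinol centre forms without control, which does not matter because C9 becomes trigonal in the key step.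

Step 10
Reactants: 17 the carbinol of step 9; 18 sodium 4-methylbenzenesulfinate
Product: 20 (10R)-10-{2-[(4-hydroxy-3-methoxyphenyl)(4-methylbenzenesulfonyl)methyl]-4,5-dimethoxyphenyl}-3,5,7-trimethoxy-9,10-dihydrophenanthrene-1-carbaldehyde (either epimer at the sulfonyl carbon, the future C9), via hydroxy aldehyde 19 (not isolated)
Conditions: 18 (4 equiv), 1 M aq. HCl (4 equiv), THF, 0 °C to rt
Reagents that add atoms: water, O
Why: Aqueous acid hydrolyses the tetrahydropyranyl ether and the dimethyl acetal and ionises the doubly para-oxygen-stabilised diarylmethanol, and the cation is captured at sulfur by the sulfinate (SN1 substitution giving the thermodynamically favoured sulfone), the excess sulfinate in a nucleophilic aqueous medium keeping the cation from alkylating ring A.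

Step 11
Reactants: 20 the sulfone aldehyde of step 10
Product: 23 (8R,9S)-pentacyclic C10 ketone (target skeleton with C10 as C=O, two OMe on ring A, two on ring B, one on ring D, ring C as 4-hydroxy-3-methoxyphenyl), via para-quinone methide 21 (not isolated), via Breslow intermediate 22 (not isolated)
Conditions: (5aS,10bR)-2-(pentafluorophenyl)-5a,10b-dihydro-4H,6H-indeno[2,1-b][1,2,4]triazolo[4,3-d][1,4]oxazin-2-ium tetrafluoroborate (20 mol %), Cs2CO3 (1.5 equiv), 4 Å molecular sieves, CH2Cl2 (0.01 M), rt
Reagents that add atoms: none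
Why: Proposed new method: Cs2CO3 removes the phenol proton and expels toluenesulfinate to give the para-quinone methide 21, whose exocyclic carbon C9 carries only ring B and hydrogen and so cannot tautomerise, while the triazolylidene freed by the same base adds to the ring D aldehyde and, after proton transfer, gives the Breslow intermediate 22. Its nucleophilic carbon C10 attacks C9 in a Stetter-type 1,6-addition that restores aromatic ring C as its phenoxide, and collapse of the tetrahedral adduct releases the carbene and leaves the C10 ketone. The closest known reaction types are the intermolecular carbene-catalysed 1,6-addition of aromatic aldehydes to isolated para-quinone methides and the intramolecular Stetter reaction onto enoates; neither has been run on a quinone methide released in situ in the same molecule or used to close a seven-membered ring. The single ring closure is 7-exo-trig (C10 onto C9, the C9=C double bond lying outside the new ring). C9 is the only new stereocentre: the C8 centre in the forming ring and the matched chiral carbene direct C10 to the quinone methide face that places H9 cis to H8, and because C9 is alpha to the ketone and doubly benzylic the carbonate base can equilibrate it to that epimer. The step needs intramolecular acyl-anion addition to win over benzoin coupling and intermolecular capture of the quinone methide; high dilution, the slow heterogeneous release of 21, and the placement of C10 and C9 on rings D and B that are both bonded to C8 (only the seven-membered closure is within reach) should secure this.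

Step 12
Reactants: 23 (8R,9S)-pentacyclic C10 ketone
Product: 24 (8R,9S)-pentacyclic C10 alcohol (mixture of C10 epimers)
Conditions: NaBH4, THF/MeOH, 0 °C
Reagents that add atoms: none
Why: Hydride reduction of the aryl ketone with NaBH4 gives the benzylic alcohol, whose C10 configuration is irrelevant because the oxygen is removed in step 13.

Step 13
Reactants: 24 (8R,9S)-pentacyclic C10 alcohol
Product: 26 (8R,9S)-10-deoxy pentacycle (hexa-O-methyl target with free 4-OH on ring C), via bis(trifluoroacetate) 25 (not isolated)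
Conditions: (CF3CO)2O (3 equiv), EtOAc, 0 °C; then 10% Pd/C, H2 (3 atm), rt; then MeOH, aq. NaHCO3
Reagents that add atoms: none
Why: The benzylic alcohol is activated in situ as its trifluoroacetate and cleaved by palladium-catalysed hydrogenolysis, a surface process that needs no free cation so that the neighbouring C9 centre is not disturbed, and the aryl trifluoroacetate is cleaved during the methanolic bicarbonate work-up.

Step 14
Reactants: 26 (8R,9S)-10-deoxy pentacycle
Product: 27 CNP0306974.1, the (8R,9S) heptaphenol
Conditions: BBr3 (12 equiv), CH2Cl2, −78 °C to rt; MeOH, then H2O; under argon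
Reagents that add atoms: none
Why: BBr3 cleaves all six aryl methyl ethers by Lewis acid–base complexation and bromide attack at methyl (global demethylation), conditions under which the two C–H stereocentres have no path to epimerise.

**Compound list**

1 | 3,5-dibromoanisole | COc1cc(Br)cc(Br)c1 | starting material
2 | (2,6-dibromo-4-methoxyphenyl)lithium | [Li]c1c(Br)cc(OC)cc1Br | intermediate (not isolated)
3 | 2,6-dibromo-4-methoxybenzaldehyde | COc1cc(Br)c(C=O)c(Br)c1 | intermediate
4 | diethyl (3,5-dimethoxybenzyl)phosphonate | CCOP(=O)(Cc1cc(OC)cc(OC)c1)OCC | starting material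
5 | (E)-1,3-dibromo-2-[2-(3,5-dimethoxyphenyl)ethenyl]-5-methoxybenzene | COc1cc(Br)c(/C=C/c2cc(OC)cc(OC)c2)c(Br)c1 | intermediate
6 | 1,3-dibromo-2-[2-(3,5-dimethoxyphenyl)ethyl]-5-methoxybenzene | COc1cc(Br)c(CCc2cc(OC)cc(OC)c2)c(Br)c1 | intermediate
7 | {3-bromo-2-[2-(3,5-dimethoxyphenyl)ethyl]-5-methoxyphenyl}lithium | [Li]c1cc(OC)cc(Br)c1CCc1cc(OC)cc(OC)c1 | intermediate (not isolated)
8 | 3-bromo-2-[2-(3,5-dimethoxyphenyl)ethyl]-5-methoxybenzaldehyde | COc1cc(Br)c(CCc2cc(OC)cc(OC)c2)c(C=O)c1 | intermediate
9 | 3,5,7-trimethoxy-9,10-dihydrophenanthrene-1-carbaldehyde | COc1cc(OC)c2c(c1)CCc1c(C=O)cc(OC)cc-21 | intermediate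
10 | 1-bromo-2-iodo-4,5-dimethoxybenzene | COc1cc(Br)c(I)cc1OC | starting material
11 | 3,3-dimethyl-2-{[(E)-(3,5,7-trimethoxy-9,10-dihydrophenanthren-1-yl)methylidene]amino}butanoic acid (transient aldimine, tert-leucine unit drawn without its configuration) | COc1cc(OC)c2c(c1)CCc1c(/C=N/C(C(C)(C)C)C(=O)O)cc(OC)cc-21 | intermediate (not isolated)
12 | (10S)-10-(2-bromo-4,5-dimethoxyphenyl)-3,5,7-trimethoxy-9,10-dihydrophenanthrene-1-carbaldehyde | COc1cc(OC)c2c(c1)C[C@H](c1cc(OC)c(OC)cc1Br)c1c(C=O)cc(OC)cc-21 | intermediate
13 | (10S)-10-(2-bromo-4,5-dimethoxyphenyl)-1-(dimethoxymethyl)-3,5,7-trimethoxy-9,10-dihydrophenanthrene | COc1cc(OC)c2c(c1)C[C@H](c1cc(OC)c(OC)cc1Br)c1c(C(OC)OC)cc(OC)cc-21 | intermediate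
14 | vanillin (4-hydroxy-3-methoxybenzaldehyde) | COc1cc(C=O)ccc1O | starting material
15 | 3-methoxy-4-(oxan-2-yloxy)benzaldehyde (racemic) | COc1cc(C=O)ccc1OC1CCCCO1 | intermediate
16 | {2-[(10R)-1-(dimethoxymethyl)-3,5,7-trimethoxy-9,10-dihydrophenanthren-10-yl]-4,5-dimethoxyphenyl}lithium | COc1cc(OC)c2c(c1)C[C@H](c1cc(OC)c(OC)cc1[Li])c1c(C(OC)OC)cc(OC)cc-21 | intermediate (not isolated)
17 | {2-[(10R)-1-(dimethoxymethyl)-3,5,7-trimethoxy-9,10-dihydrophenanthren-10-yl]-4,5-dimethoxyphenyl}[3-methoxy-4-(oxan-2-yloxy)phenyl]methanol (epimer mixture at the carbinol and oxane acetal carbons) | COc1cc(OC)c2c(c1)C[C@H](c1cc(OC)c(OC)cc1C(O)c1ccc(OC3CCCCO3)c(OC)c1)c1c(C(OC)OC)cc(OC)cc-21 | intermediate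
18 | sodium 4-methylbenzenesulfinate | Cc1ccc(S(=O)[O-])cc1.[Na+] | starting material
19 | (10R)-10-{2-[hydroxy(4-hydroxy-3-methoxyphenyl)methyl]-4,5-dimethoxyphenyl}-3,5,7-trimethoxy-9,10-dihydrophenanthrene-1-carbaldehyde (carbinol epimers) | COc1cc(OC)c2c(c1)C[C@H](c1cc(OC)c(OC)cc1C(O)c1ccc(O)c(OC)c1)c1c(C=O)cc(OC)cc-21 | intermediate (not isolated)
20 | (10R)-10-{2-[(4-hydroxy-3-methoxyphenyl)(4-methylbenzenesulfonyl)methyl]-4,5-dimethoxyphenyl}-3,5,7-trimethoxy-9,10-dihydrophenanthrene-1-carbaldehyde (either epimer at the sulfonyl carbon) | COc1cc(OC)c2c(c1)C[C@H](c1cc(OC)c(OC)cc1C(c1ccc(O)c(OC)c1)S(=O)(=O)c1ccc(C)cc1)c1c(C=O)cc(OC)cc-21 | intermediate (key-step precursor)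
21 | (10R)-10-{4,5-dimethoxy-2-[(3-methoxy-4-oxocyclohexa-2,5-dien-1-ylidene)methyl]phenyl}-3,5,7-trimethoxy-9,10-dihydrophenanthrene-1-carbaldehyde (para-quinone methide, E/Z unspecified) | COc1cc(OC)c2c(c1)C[C@H](c1cc(OC)c(OC)cc1C=C1C=CC(=O)C(OC)=C1)c1c(C=O)cc(OC)cc-21 | intermediate (not isolated)
22 | Breslow intermediate: enaminol from the formyl carbon of 21 and the (5aS,10bR)-2-(pentafluorophenyl)triazolylidene | COc1cc(OC)c2c(c1)C[C@H](c1cc(OC)c(OC)cc1C=C1C=CC(=O)C(OC)=C1)c1c(C(O)=C3N(c4c(F)c(F)c(F)c(F)c4F)N=C4CO[C@H]5Cc6ccccc6[C@H]5N34)cc(OC)cc-21 | intermediate (not isolated)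
23 | (8R,9S)-pentacyclic C10 ketone, hexamethyl ether with free 4-OH on ring C | COc1cc(OC)c2c(c1)C[C@@H]1c3cc(OC)c(OC)cc3[C@H](c3ccc(O)c(OC)c3)C(=O)c3cc(OC)cc-2c31 | intermediate (key-step product)
24 | (8R,9S)-pentacyclic C10 alcohol (C10 epimers) | COc1cc(OC)c2c(c1)C[C@@H]1c3cc(OC)c(OC)cc3[C@H](c3ccc(O)c(OC)c3)C(O)c3cc(OC)cc-2c31 | intermediate
25 | (8R,9S)-C10 trifluoroacetate with ring C aryl trifluoroacetate | COc1cc(OC)c2c(c1)C[C@@H]1c3cc(OC)c(OC)cc3[C@H](c3ccc(OC(=O)C(F)(F)F)c(OC)c3)C(OC(=O)C(F)(F)F)c3cc(OC)cc-2c31 | intermediate (not isolated)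
26 | (8R,9S)-10-deoxy pentacycle (hexa-O-methyl target, free 4-OH on ring C) | COc1cc(OC)c2c(c1)C[C@@H]1c3cc(OC)c(OC)cc3[C@H](c3ccc(O)c(OC)c3)Cc3cc(OC)cc-2c31 | intermediate
27 | CNP0306974.1, (8R,9S) | Oc1cc(O)c2c(c1)C[C@@H]1c3cc(O)c(O)cc3[C@H](c3ccc(O)c(O)c3)Cc3cc(O)cc-2c31 | target

**Step count and risks**

Total step count: 14. Longest linear sequence: 13 steps (steps 1–7 and 9–14 from 3,5-dibromoanisole; step 8 is a one-step branch).

Steps most likely to fail:

1. Step 11 (Proposed new method). The Breslow intermediate may be diverted into intermolecular benzoin-type coupling, or the carbene may add reversibly to C9 of the quinone methide and stall turnover while the quinone methide oligomerises. The fallback uses known chemistry; it sets out from carbinol 17 and comes back at 26. Oxidation of 17 with MnO2 in CH2Cl2 gives the diaryl ketone {2-[(10R)-1-(dimethoxymethyl)-3,5,7-trimethoxy-9,10-dihydrophenanthren-10-yl]-4,5-dimethoxyphenyl}[3-methoxy-4-(oxan-2-yloxy)phenyl]methanone F1. Brief treatment with 1 M HCl in THF unmasks the keto aldehyde (10R)-10-[2-(4-hydroxy-3-methoxybenzoyl)-4,5-dimethoxyphenyl]-3,5,7-trimethoxy-9,10-dihydrophenanthrene-1-carbaldehyde F2. Intramolecular McMurry coupling (low-valent titanium from TiCl4 and Zn, pyridine, THF, reflux, slow addition) joins C9 and C10 as the (8R)-pentacyclic C9=C10 alkene F3. Hydrogenation (H2, 10% Pd/C, EtOAc) should add hydrogen from the less hindered face, the one carrying H8, and give 26 with H9 cis to H8. The C9–C10 bond is then made by reductive carbonyl coupling instead of acyl-anion addition, and steps 10 to 13 are not needed.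

2. Step 6. The tert-leucine palladacycle may discriminate poorly between the two enantiotopic C8–H bonds of the ring methylene, so that C8 forms with low enantiomeric purity. The fallback sets out from 9 and comes back at 20, and secures C8 by separating covalent diastereomers instead of by catalyst control. Arylation of 9 with 10 using glycine as the achiral transient directing group gives racemic 10-(2-bromo-4,5-dimethoxyphenyl)-3,5,7-trimethoxy-9,10-dihydrophenanthrene-1-carbaldehyde F4. Condensation with (1R,2R)-1,2-diphenylethane-1,2-diol (TsOH, toluene, reflux, water removal) gives two diastereomeric dioxolanes: the (10S)-(4R,5R)-4,5-diphenyl-1,3-dioxolane F5 and the (10R)-(4R,5R)-4,5-diphenyl-1,3-dioxolane F6, separated by crystallisation or chromatography; F6 is set aside. F5 takes the place of 13 under the conditions of step 9 and gives the carbinol with the chiral dioxolane F7. The medium of step 10, warmed to 40 °C, removes the diol (recovered) and the tetrahydropyranyl group and installs the sulfone, giving 20.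

3. Step 10. The diarylmethyl cation may alkylate the electron-rich ring A (Friedel–Crafts closure onto the ring A carbon next to C7) faster than the sulfinate captures it. The fallback sets out from 13 and comes back at 20 without forming a cation at C9. Commercial 4-(hydroxymethyl)-2-methoxyphenol and 18 in aqueous formic acid give 2-methoxy-4-[(4-methylbenzenesulfonyl)methyl]phenol F8, and 3,4-dihydro-2H-pyran with pyridinium p-toluenesulfonate gives its tetrahydropyranyl ether F9. Palladium-catalysed alpha-arylation of sulfone F9 with aryl bromide 13 (Pd(OAc)2, XPhos, LiOtBu, toluene, 100 °C; oxidative addition of zerovalent palladium, transmetalation with the alpha-sulfonyl carbanion, reductive elimination) gives the fully protected diarylmethyl sulfone F10. Pyridinium p-toluenesulfonate in acetone/water at 40 °C then removes the acetal and the tetrahydropyranyl group to give 20.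

**Further compounds**

F1 | step 11 | {2-[(10R)-1-(dimethoxymethyl)-3,5,7-trimethoxy-9,10-dihydrophenanthren-10-yl]-4,5-dimethoxyphenyl}[3-methoxy-4-(oxan-2-yloxy)phenyl]methanone | COc1cc(OC)c2c(c1)C[C@H](c1cc(OC)c(OC)cc1C(=O)c1ccc(OC3CCCCO3)c(OC)c1)c1c(C(OC)OC)cc(OC)cc-21
F2 | step 11 | (10R)-10-[2-(4-hydroxy-3-methoxybenzoyl)-4,5-dimethoxyphenyl]-3,5,7-trimethoxy-9,10-dihydrophenanthrene-1-carbaldehyde | COc1cc(OC)c2c(c1)C[C@H](c1cc(OC)c(OC)cc1C(=O)c1ccc(O)c(OC)c1)c1c(C=O)cc(OC)cc-21
F3 | step 11 | (8R)-pentacyclic C9=C10 alkene, hexamethyl ether with free 4-OH on ring C | COc1cc(OC)c2c(c1)C[C@@H]1c3cc(OC)c(OC)cc3C(c3ccc(O)c(OC)c3)=Cc3cc(OC)cc-2c31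
F4 | step 6 | racemic 10-(2-bromo-4,5-dimethoxyphenyl)-3,5,7-trimethoxy-9,10-dihydrophenanthrene-1-carbaldehyde | COc1cc(OC)c2c(c1)CC(c1cc(OC)c(OC)cc1Br)c1c(C=O)cc(OC)cc-21
F5 | step 6 | (4R,5R)-2-[(10S)-10-(2-bromo-4,5-dimethoxyphenyl)-3,5,7-trimethoxy-9,10-dihydrophenanthren-1-yl]-4,5-diphenyl-1,3-dioxolane | COc1cc(OC)c2c(c1)C[C@H](c1cc(OC)c(OC)cc1Br)c1c(C3O[C@H](c4ccccc4)[C@@H](c4ccccc4)O3)cc(OC)cc-21
F6 | step 6 | (4R,5R)-2-[(10R)-10-(2-bromo-4,5-dimethoxyphenyl)-3,5,7-trimethoxy-9,10-dihydrophenanthren-1-yl]-4,5-diphenyl-1,3-dioxolane | COc1cc(OC)c2c(c1)C[C@@H](c1cc(OC)c(OC)cc1Br)c1c(C3O[C@H](c4ccccc4)[C@@H](c4ccccc4)O3)cc(OC)cc-21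
F7 | step 6 | {2-[(10R)-1-[(4R,5R)-4,5-diphenyl-1,3-dioxolan-2-yl]-3,5,7-trimethoxy-9,10-dihydrophenanthren-10-yl]-4,5-dimethoxyphenyl}[3-methoxy-4-(oxan-2-yloxy)phenyl]methanol (epimer mixture at the carbinol and oxane acetal carbons) | COc1cc(OC)c2c(c1)C[C@H](c1cc(OC)c(OC)cc1C(O)c1ccc(OC3CCCCO3)c(OC)c1)c1c(C3O[C@H](c4ccccc4)[C@@H](c4ccccc4)O3)cc(OC)cc-21
F8 | step 10 | 2-methoxy-4-[(4-methylbenzenesulfonyl)methyl]phenol | COc1cc(CS(=O)(=O)c2ccc(C)cc2)ccc1O
F9 | step 10 | 2-{2-methoxy-4-[(4-methylbenzenesulfonyl)methyl]phenoxy}oxane (racemic) | COc1cc(CS(=O)(=O)c2ccc(C)cc2)ccc1OC1CCCCO1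
F10 | step 10 | (10R)-1-(dimethoxymethyl)-10-{4,5-dimethoxy-2-[[3-methoxy-4-(oxan-2-yloxy)phenyl](4-methylbenzenesulfonyl)methyl]phenyl}-3,5,7-trimethoxy-9,10-dihydrophenanthrene (epimer mixture) | COc1cc(OC)c2c(c1)C[C@H](c1cc(OC)c(OC)cc1C(c1ccc(OC3CCCCO3)c(OC)c1)S(=O)(=O)c1ccc(C)cc1)c1c(C(OC)OC)cc(OC)cc-21
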